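**Retrosynthetic overview** (the side chain is numbered as the dodeca-2,6,11-trienoic acid: C1 = CO2H, C10 = carbinol carbon, C12 = carbon on the ring)
1. The C9–C10 bond is cut. An (R)-allylic N,N-diisopropylcarbamate (C10–C12 plus the protected hydroquinone ring) and a primary pinacol boronate (C1–C9) are joined in one pot by lithiation–borylation–oxidation. The 1,2-metalate shift makes the C9–C10 bond and the quaternary C10 stereocentre, and boron-to-oxygen exchange gives the tertiary hydroxyl.
2. Enabling feature: C10 is a carbinol carbon flanked by the C11=C12 double bond, which is conjugated with the hydroquinone ring. Its C–H in the carbamate is therefore acidified by the allyl/aryl π system and by the carbamate dipole, and it becomes a configurationally defined carbenoid. C9 is an unhindered CH2 that migrates readily from boron.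
3. The carbamate comes from 2,5-dimethoxy-4-methylbenzaldehyde: demethylation, silylation, E-selective Wittig reaction, CBS reduction (the only stereocentre-forming step; its configuration is later transferred to C10), carbamoylation.
4. The boronate comes from geranyl chloride: 6,7-epoxide as a masked aldehyde, deborylative alkylation with CH2(Bpin)2 (installs C9–B), periodate cleavage, E-selective Wittig reaction with an α-(4-methylpent-3-enyl) phosphorane.
5. No ring is formed. The benzene ring is carried from the start and the oxirane is a temporary mask that is cleaved again. One fluoride step frees both phenols and the acid.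

Key step: step 12

Assumption: the lithiated secondary allylic carbamate is taken to be borylated by the boronic ester with retention and to rearrange with inversion, as secondary benzylic carbamates do; the (R)-carbamate is chosen on that basis, and the enantiomeric oxazaborolidine would be used in the reduction if the sense proved opposite.

**Route**

Step 1
Reactants: 1 2,5-dimethoxy-4-methylbenzaldehyde
Product: 2 2,5-dihydroxy-4-methylbenzaldehyde
Conditions: BBr3, CH2Cl2, −78 °C to rt; then H2O
Reagents that add atoms: none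
Why: BBr3 cleaves both aryl methyl ethers by Lewis acid complexation and SN2 attack of bromide on the methyl groups (aryl methyl ether demethylation), and the aldehyde is recovered on aqueous work-up.

Step 2
Reactants: 2 2,5-dihydroxy-4-methylbenzaldehyde
Product: 3 4-methyl-2,5-bis(triisopropylsilyloxy)benzaldehyde
Conditions: TIPSOTf, 2,6-lutidine, CH2Cl2, 0 °C to rt
Reagents that add atoms: triisopropylsilyl trifluoromethanesulfonate, CC(C)[Si](C(C)C)(C(C)C)OS(=O)(=O)C(F)(F)F
Why: Silyl ether formation with the reactive silyl triflate and a hindered pyridine base should cover both phenols, including the hydrogen-bonded one ortho to the aldehyde, with bulky groups that resist organolithium reagents and leave with fluoride.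

Step 3
Reactants: 3 4-methyl-2,5-bis(triisopropylsilyloxy)benzaldehyde; 4 1-(triphenylphosphoranylidene)propan-2-one
Product: 5 (E)-4-[4-methyl-2,5-bis(triisopropylsilyloxy)phenyl]but-3-en-2-one
Conditions: toluene, 90 °C
Reagents that add atoms: none
Why: Wittig olefination with a ketone-stabilised ylide should give the E enone selectively and leaves the aryl silyl ethers untouched.

Step 4
Reactants: 5 (E)-4-[4-methyl-2,5-bis(triisopropylsilyloxy)phenyl]but-3-en-2-one
Product: 6 (2R,3E)-4-[4-methyl-2,5-bis(triisopropylsilyloxy)phenyl]but-3-en-2-ol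
Conditions: (S)-2-methyl-CBS-oxazaborolidine (10 mol%), BH3·SMe2, THF, −30 °C; then MeOH
Reagents that add atoms: none
Why: In the Corey–Bakshi–Shibata reduction the (S)-oxazaborolidine binds borane and the ketone with the large alkenyl group turned away from the catalyst, so hydride is delivered to one carbonyl face and the (R)-allylic alcohol is expected, 1,2-reduction being much faster than alkene hydroboration at this temperature.

Step 5
Reactants: 6 (2R,3E)-4-[4-methyl-2,5-bis(triisopropylsilyloxy)phenyl]but-3-en-2-ol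
Product: 7 (2R,3E)-4-[4-methyl-2,5-bis(triisopropylsilyloxy)phenyl]but-3-en-2-yl N,N-diisopropylcarbamate
Conditions: iPr2NCOCl, Et3N, toluene, 90 °C
Reagents that add atoms: N,N-diisopropylcarbamoyl chloride, CC(C)N(C(C)C)C(Cl)=O
Why: O-Carbamoylation of the secondary alcohol (acyl substitution) installs the group that later directs lithiation and acts as leaving group, without touching the stereocentre.

Step 6
Reactants: 8 geranyl chloride, (2E)-1-chloro-3,7-dimethylocta-2,6-diene
Product: 9 (E)-6,7-epoxygeranyl chloride, 3-[(3E)-5-chloro-3-methylpent-3-enyl]-2,2-dimethyloxirane (racemic)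
Conditions: mCPBA, CH2Cl2, 0 °C
Reagents that add atoms: 3-chloroperoxybenzoic acid, OOC(=O)c1cccc(Cl)c1
Why: Prilezhaev epoxidation should select the electron-rich 6,7-alkene because the allylic chloride deactivates the 2,3-alkene, and the new stereocentre is formed as a racemate that step 8 destroys.

Step 7
Reactants: 9 (E)-6,7-epoxygeranyl chloride; 10 bis(4,4,5,5-tetramethyl-1,3,2-dioxaborolan-2-yl)methane
Product: 11 2-[(3E)-6-(3,3-dimethyloxiran-2-yl)-4-methylhex-3-enyl]-4,4,5,5-tetramethyl-1,3,2-dioxaborolane (racemic)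
Conditions: 10, NaOtBu, THF, rt, 15 min; then 9, rt
Reagents that add atoms: none
Why: In this alkoxide-promoted deborylative alkylation tert-butoxide adds to one boron of 10 and releases an α-boryl carbanion that displaces the primary allylic chloride by SN2, which keeps the E alkene and leaves the hindered epoxide intact.

Step 8
Reactants: 11 2-[(3E)-6-(3,3-dimethyloxiran-2-yl)-4-methylhex-3-enyl]-4,4,5,5-tetramethyl-1,3,2-dioxaborolane
Product: 12 (4E)-4-methyl-7-(4,4,5,5-tetramethyl-1,3,2-dioxaborolan-2-yl)hept-4-enal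
Conditions: H5IO6, THF/Et2O, 0 °C
Reagents that add atoms: none
Why: Periodic acid opens the trisubstituted epoxide at the tertiary carbon and cleaves the resulting glycol (glycol cleavage) to the aldehyde, which keeps the epoxide oxygen, and acetone, and a short exposure at 0 °C should spare the alkyl pinacol boronate.

Step 9
Reactants: 13 (triphenylphosphoranylidene)ketene; 14 2-(trimethylsilyl)ethanol
Product: 15 2-(trimethylsilyl)ethyl (triphenylphosphoranylidene)acetate
Conditions: toluene, 80 °C
Reagents that add atoms: none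
Why: Addition of the alcohol across the cumulated ylide (Bestmann ylide) should give the ester-stabilised phosphorane directly and without a by-product.

Step 10
Reactants: 15 2-(trimethylsilyl)ethyl (triphenylphosphoranylidene)acetate; 16 5-bromo-2-methylpent-2-ene
Product: 18 2-(trimethylsilyl)ethyl 6-methyl-2-(triphenylphosphoranylidene)hept-5-enoate, via phosphonium bromide 17 (not isolated)
Conditions: NaI (cat.), MeCN, 80 °C; then aq NaOH, CH2Cl2, rt
Reagents that add atoms: none
Why: C-Alkylation of the stabilised ylide by the primary halide, activated in situ as the iodide (SN2), gives the phosphonium salt, which aqueous NaOH deprotonates to the α-substituted ylide.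

Step 11
Reactants: 12 (4E)-4-methyl-7-(4,4,5,5-tetramethyl-1,3,2-dioxaborolan-2-yl)hept-4-enal; 18 2-(trimethylsilyl)ethyl 6-methyl-2-(triphenylphosphoranylidene)hept-5-enoate
Product: 19 2-(trimethylsilyl)ethyl (2E,6E)-6-methyl-2-(4-methylpent-3-enyl)-9-(4,4,5,5-tetramethyl-1,3,2-dioxaborolan-2-yl)nona-2,6-dienoate
Conditions: toluene, 80 °C
Reagents that add atoms: none
Why: Wittig olefination with the α-branched ester-stabilised ylide should place the ester trans to the chain of the aldehyde (E trisubstituted enoate) and does not affect the alkyl boronate.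

Step 12
Reactants: 7 (2R,3E)-4-[4-methyl-2,5-bis(triisopropylsilyloxy)phenyl]but-3-en-2-yl N,N-diisopropylcarbamate (1.3 equiv); 19 2-(trimethylsilyl)ethyl (2E,6E)-6-methyl-2-(4-methylpent-3-enyl)-9-(4,4,5,5-tetramethyl-1,3,2-dioxaborolan-2-yl)nona-2,6-dienoate (1.0 equiv)
Product: 23 2-(trimethylsilyl)ethyl (2E,6E,10S,11E)-10-hydroxy-6,10-dimethyl-2-(4-methylpent-3-enyl)-12-[4-methyl-2,5-bis(triisopropylsilyloxy)phenyl]dodeca-2,6,11-trienoate, via lithiated carbamate 20 (not isolated), via lithium boronate complex 21 (not isolated), via tertiary boronic ester 22 (not isolated)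
Conditions: sBuLi (1.2 equiv), TMEDA, Et2O, −78 °C; then 19, −78 °C to rt; then NaOH, H2O2, THF/H2O, 0 °C
Reagents that add atoms: hydrogen peroxide, OO
Why: sBuLi/TMEDA removes the C10–H of 7 with retention to give the chelated α-carbamoyloxy allyllithium 20, which adds to boron of 19 with retention to form boronate complex 21; on warming the C9 methylene migrates from boron to C10 antiperiplanar to the departing carbamate (1,2-metalate rearrangement, inversion at C10) to give 22, and alkaline H2O2 replaces boron by hydroxyl with retention. The closest known reaction type is the lithiation–borylation of enantioenriched secondary allylic and benzylic carbamates with primary alkyl boronic esters (Matteson-type 1,2-shift of a boronate complex) followed by oxidation to tertiary alcohols. No ring is closed. The C10 stereocentre is controlled only by the stereocentre of 7: retention in lithiation and borylation, inversion in the shift and retention in the oxidation should convert the (R)-carbamate into the (S)-alcohol. The step needs borylation at C10 and not at the benzylic C12 terminus, which the carbamate-chelated lithium at C10 and the hindered aryl-bearing C12 (ortho silyloxy group) should secure, and it needs the E geometry of C11=C12 to persist, which −78 °C favours. It also needs boron to outcompete the ester carbonyl of 19 for the organolithium, which fast complexation at boron and the hindered, conjugated α,β-disubstituted ester should secure, all sBuLi being consumed by the excess of 7 beforehand.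

Step 13
Reactants: 23 2-(trimethylsilyl)ethyl (2E,6E,10S,11E)-10-hydroxy-6,10-dimethyl-2-(4-methylpent-3-enyl)-12-[4-methyl-2,5-bis(triisopropylsilyloxy)phenyl]dodeca-2,6,11-trienoate
Product: 24 (2E,6E,10S,11E)-12-(2,5-dihydroxy-4-methylphenyl)-10-hydroxy-6,10-dimethyl-2-(4-methylpent-3-enyl)dodeca-2,6,11-trienoic acid (CNP0134639.1)
Conditions: TBAF, THF (degassed, argon), 0 °C to rt; then AcOH
Reagents that add atoms: none
Why: Fluoride attacks silicon, so the two aryl silyl ethers are cleaved and the 2-(trimethylsilyl)ethyl ester fragments with loss of ethene (fluoride-induced β-elimination), which should release the hydroquinone and the acid without exposing the tertiary allylic alcohol to strong acid, argon keeping the hydroquinone from oxidation.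

**Compound list**
1 | 2,5-dimethoxy-4-methylbenzaldehyde | COc1cc(C)c(OC)cc1C=O | starting material
2 | 2,5-dihydroxy-4-methylbenzaldehyde | Cc1cc(O)c(C=O)cc1O | intermediate
3 | 4-methyl-2,5-bis(triisopropylsilyloxy)benzaldehyde | Cc1cc(O[Si](C(C)C)(C(C)C)C(C)C)c(C=O)cc1O[Si](C(C)C)(C(C)C)C(C)C | intermediate
4 | 1-(triphenylphosphoranylidene)propan-2-one | CC(=O)C=P(c1ccccc1)(c1ccccc1)c1ccccc1 | starting material
5 | (E)-4-[4-methyl-2,5-bis(triisopropylsilyloxy)phenyl]but-3-en-2-one | CC(=O)/C=C/c1cc(O[Si](C(C)C)(C(C)C)C(C)C)c(C)cc1O[Si](C(C)C)(C(C)C)C(C)C | intermediate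
6 | (2R,3E)-4-[4-methyl-2,5-bis(triisopropylsilyloxy)phenyl]but-3-en-2-ol | C[C@@H](O)/C=C/c1cc(O[Si](C(C)C)(C(C)C)C(C)C)c(C)cc1O[Si](C(C)C)(C(C)C)C(C)C | intermediate
7 | (2R,3E)-4-[4-methyl-2,5-bis(triisopropylsilyloxy)phenyl]but-3-en-2-yl N,N-diisopropylcarbamate | C[C@@H](OC(=O)N(C(C)C)C(C)C)/C=C/c1cc(O[Si](C(C)C)(C(C)C)C(C)C)c(C)cc1O[Si](C(C)C)(C(C)C)C(C)C | intermediate
8 | geranyl chloride, (2E)-1-chloro-3,7-dimethylocta-2,6-diene | CC(C)=CCC/C(C)=C/CCl | starting material
9 | (E)-6,7-epoxygeranyl chloride, 3-[(3E)-5-chloro-3-methylpent-3-enyl]-2,2-dimethyloxirane (racemic) | CC1(C)OC1CC/C(C)=C/CCl | intermediate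
10 | bis(4,4,5,5-tetramethyl-1,3,2-dioxaborolan-2-yl)methane | CC1(C)OB(CB2OC(C)(C)C(C)(C)O2)OC1(C)C | starting material
11 | 2-[(3E)-6-(3,3-dimethyloxiran-2-yl)-4-methylhex-3-enyl]-4,4,5,5-tetramethyl-1,3,2-dioxaborolane (racemic) | CC1(C)OC1CC/C(C)=C/CCB2OC(C)(C)C(C)(C)O2 | intermediate
12 | (4E)-4-methyl-7-(4,4,5,5-tetramethyl-1,3,2-dioxaborolan-2-yl)hept-4-enal | O=CCC/C(C)=C/CCB1OC(C)(C)C(C)(C)O1 | intermediate
13 | (triphenylphosphoranylidene)ketene | O=C=C=P(c1ccccc1)(c1ccccc1)c1ccccc1 | starting material
14 | 2-(trimethylsilyl)ethanol | C[Si](C)(C)CCO | starting material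
15 | 2-(trimethylsilyl)ethyl (triphenylphosphoranylidene)acetate | C[Si](C)(C)CCOC(=O)C=P(c1ccccc1)(c1ccccc1)c1ccccc1 | intermediate
16 | 5-bromo-2-methylpent-2-ene | CC(C)=CCCBr | starting material
17 | [6-methyl-1-oxo-1-[2-(trimethylsilyl)ethoxy]hept-5-en-2-yl]triphenylphosphonium bromide (racemic) | CC(C)=CCCC(C(=O)OCC[Si](C)(C)C)[P+](c1ccccc1)(c1ccccc1)c1ccccc1.[Br-] | intermediate
18 | 2-(trimethylsilyl)ethyl 6-methyl-2-(triphenylphosphoranylidene)hept-5-enoate | CC(C)=CCCC(C(=O)OCC[Si](C)(C)C)=P(c1ccccc1)(c1ccccc1)c1ccccc1 | intermediate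
19 | 2-(trimethylsilyl)ethyl (2E,6E)-6-methyl-2-(4-methylpent-3-enyl)-9-(4,4,5,5-tetramethyl-1,3,2-dioxaborolan-2-yl)nona-2,6-dienoate | CC(C)=CCC/C(=C\CC/C(C)=C/CCB1OC(C)(C)C(C)(C)O1)C(=O)OCC[Si](C)(C)C | intermediate
20 | (2R,3E)-2-lithio-4-[4-methyl-2,5-bis(triisopropylsilyloxy)phenyl]but-3-en-2-yl N,N-diisopropylcarbamate (lithium in the place of the former hydrogen) | C[C@@]([Li])(OC(=O)N(C(C)C)C(C)C)/C=C/c1cc(O[Si](C(C)C)(C(C)C)C(C)C)c(C)cc1O[Si](C(C)C)(C(C)C)C(C)C | intermediate
21 | lithium boronate complex: boron of 19 bound to the carbamate-bearing carbon of 20 (R at that carbon, boron in the place of lithium) | CC(C)=CCC/C(=C\CC/C(C)=C/CC[B-]1(OC(C)(C)C(C)(C)O1)[C@](C)(OC(=O)N(C(C)C)C(C)C)/C=C/c1cc(O[Si](C(C)C)(C(C)C)C(C)C)c(C)cc1O[Si](C(C)C)(C(C)C)C(C)C)C(=O)OCC[Si](C)(C)C.[Li+] | intermediate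
22 | 2-(trimethylsilyl)ethyl (2E,6E,10R,11E)-6,10-dimethyl-2-(4-methylpent-3-enyl)-12-[4-methyl-2,5-bis(triisopropylsilyloxy)phenyl]-10-(4,4,5,5-tetramethyl-1,3,2-dioxaborolan-2-yl)dodeca-2,6,11-trienoate (boron where the hydroxyl of 23 stands) | CC(C)=CCC/C(=C\CC/C(C)=C/CC[C@](C)(B1OC(C)(C)C(C)(C)O1)/C=C/c1cc(O[Si](C(C)C)(C(C)C)C(C)C)c(C)cc1O[Si](C(C)C)(C(C)C)C(C)C)C(=O)OCC[Si](C)(C)C | intermediate
23 | 2-(trimethylsilyl)ethyl (2E,6E,10S,11E)-10-hydroxy-6,10-dimethyl-2-(4-methylpent-3-enyl)-12-[4-methyl-2,5-bis(triisopropylsilyloxy)phenyl]dodeca-2,6,11-trienoate | CC(C)=CCC/C(=C\CC/C(C)=C/CC[C@](C)(O)/C=C/c1cc(O[Si](C(C)C)(C(C)C)C(C)C)c(C)cc1O[Si](C(C)C)(C(C)C)C(C)C)C(=O)OCC[Si](C)(C)C | intermediate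
24 | (2E,6E,10S,11E)-12-(2,5-dihydroxy-4-methylphenyl)-10-hydroxy-6,10-dimethyl-2-(4-methylpent-3-enyl)dodeca-2,6,11-trienoic acid (CNP0134639.1) | CC(C)=CCC/C(=C\CC/C(C)=C/CC[C@](C)(O)/C=C/c1cc(O)c(C)cc1O)C(=O)O | target

**Step count**
Total steps: 13.
Longest linear sequence: 7 steps (steps 1, 2, 3, 4, 5, 12, 13).

**Steps most likely to fail**

Step 12. What may go wrong: borylation at the benzylic C12 terminus instead of C10, loss of configuration of the delocalised lithiated species before it is captured, or migration of the ortho silyl group onto the carbanion. The fallback moves the C11–C12 unit to the alkyne oxidation level, so that the carbenoid is propargylic and the E alkene is made afterwards. It sets out from 3, uses 19 unchanged and comes back to the route at 24. Aldehyde 3 is converted with TMSCHN2/nBuLi (Colvin rearrangement) into 1-ethynyl-4-methyl-2,5-bis(triisopropylsilyloxy)benzene F1. Deprotonation with nBuLi and acylation with N-methoxy-N-methylacetamide give the ynone F2. Noyori transfer hydrogenation with RuCl[(R,R)-TsDPEN](p-cymene) in iPrOH should give the (R)-propargylic alcohol F3, which is carbamoylated as in step 5 to the propargylic carbamate F4. Lithiation–borylation of F4 with 19 and oxidation under the conditions of step 12 should give the tertiary propargylic alcohol F5. Trans-hydrosilylation with (EtO)3SiH and [Cp*Ru(MeCN)3]PF6 gives the Z vinylsilane F6. TBAF/CuI then removes the vinylic silyl group with retention (E alkene) together with the three protecting groups and gives 24.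

Step 13. What may go wrong: partial air oxidation of the hydroquinone dianion under basic fluoride, or ionisation of the tertiary allylic alcohol and cyclisation onto the ortho phenol during work-up, so that mixtures result. The fallback purifies through the quinone oxidation level; it sets out from 23 and comes back at 24. After the fluoride treatment the crude product is oxidised on purpose with Ag2O in Et2O to the single quinone acid F7, which is chromatographed and then reduced with aqueous Na2S2O4 in a two-phase system at neutral pH to 24.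

Step 8. What may go wrong: hydrolytic and oxidative loss of the pinacol ester while the epoxide is cleaved, because periodate consumes any pinacol that is set free. The fallback introduces boron only after the oxidant has been used; it sets out from 9 and comes back at 19. Epoxide 9 is cleaved with H5IO6 to (4E)-6-chloro-4-methylhex-4-enal F8. Wittig reaction of F8 with 18 gives the chloro ester F9. Deborylative alkylation of F9 with 10 and NaOtBu at 0 °C gives 19.

**Further compounds**
F1 | step 12 | 1-ethynyl-4-methyl-2,5-bis(triisopropylsilyloxy)benzene | C#Cc1cc(O[Si](C(C)C)(C(C)C)C(C)C)c(C)cc1O[Si](C(C)C)(C(C)C)C(C)C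
F2 | step 12 | 4-[4-methyl-2,5-bis(triisopropylsilyloxy)phenyl]but-3-yn-2-one | CC(=O)C#Cc1cc(O[Si](C(C)C)(C(C)C)C(C)C)c(C)cc1O[Si](C(C)C)(C(C)C)C(C)C
F3 | step 12 | (2R)-4-[4-methyl-2,5-bis(triisopropylsilyloxy)phenyl]but-3-yn-2-ol | C[C@@H](O)C#Cc1cc(O[Si](C(C)C)(C(C)C)C(C)C)c(C)cc1O[Si](C(C)C)(C(C)C)C(C)C
F4 | step 12 | (2R)-4-[4-methyl-2,5-bis(triisopropylsilyloxy)phenyl]but-3-yn-2-yl N,N-diisopropylcarbamate | C[C@@H](OC(=O)N(C(C)C)C(C)C)C#Cc1cc(O[Si](C(C)C)(C(C)C)C(C)C)c(C)cc1O[Si](C(C)C)(C(C)C)C(C)C
F5 | step 12 | 2-(trimethylsilyl)ethyl (2E,6E,10S)-10-hydroxy-6,10-dimethyl-2-(4-methylpent-3-enyl)-12-[4-methyl-2,5-bis(triisopropylsilyloxy)phenyl]dodeca-2,6-dien-11-ynoate | CC(C)=CCC/C(=C\CC/C(C)=C/CC[C@](C)(O)C#Cc1cc(O[Si](C(C)C)(C(C)C)C(C)C)c(C)cc1O[Si](C(C)C)(C(C)C)C(C)C)C(=O)OCC[Si](C)(C)C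
F6 | step 12 | 2-(trimethylsilyl)ethyl (2E,6E,10S,11Z)-10-hydroxy-6,10-dimethyl-2-(4-methylpent-3-enyl)-12-[4-methyl-2,5-bis(triisopropylsilyloxy)phenyl]-12-(triethoxysilyl)dodeca-2,6,11-trienoate | CC(C)=CCC/C(=C\CC/C(C)=C/CC[C@](C)(O)/C=C(\[Si](OCC)(OCC)OCC)c1cc(O[Si](C(C)C)(C(C)C)C(C)C)c(C)cc1O[Si](C(C)C)(C(C)C)C(C)C)C(=O)OCC[Si](C)(C)C
F7 | step 13 | (2E,6E,10S,11E)-10-hydroxy-6,10-dimethyl-12-(4-methyl-3,6-dioxocyclohexa-1,4-dien-1-yl)-2-(4-methylpent-3-enyl)dodeca-2,6,11-trienoic acid | CC(C)=CCC/C(=C\CC/C(C)=C/CC[C@](C)(O)/C=C/C1=CC(=O)C(C)=CC1=O)C(=O)O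
F8 | step 8 | (4E)-6-chloro-4-methylhex-4-enal | O=CCC/C(C)=C/CCl
F9 | step 8 | 2-(trimethylsilyl)ethyl (2E,6E)-8-chloro-6-methyl-2-(4-methylpent-3-enyl)octa-2,6-dienoate | CC(C)=CCC/C(=C\CC/C(C)=C/CCl)C(=O)OCC[Si](C)(C)C
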